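**Plan**

- Numbering used throughout: ring carbons C1 (bears the chain), C2 (OH), C3 (OMe), C4 (OH), C5, C6; chain C7, C8, C9 (ester carbonyl).
- The retrosynthesis first cuts the C9–O(octadecyl) ester bond, which leads back to the six-membered aryl lactone that ties C9 to the oxygen on C2.
- It then cuts the C2–O bond of that lactone (retro-Baeyer–Villiger) to a 1-indanone with a C2–C9 bond, and finally the C2–C9 bond (retro-Friedel–Crafts) to dihydroferulic acid, which already holds C1–C9, the C3 methoxy group and the C4 oxygen.
- Enabling feature: C2 sits between C1 and the methoxy-bearing C3 and is not reached by direct ring hydroxylation. C9 is three atoms from C1, so with C6 blocked by bromine it can be bonded to C2 as a five-membered ketone (C1, C2, C9, C8, C7), and oxygen is then inserted into the C2–C9 bond.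
- Forward order: benzylation of the C4 oxygen, bromination at C6, closure of the five-membered ketone, ring expansion to the six-membered lactone, hydrogenolysis of bromine and benzyl, and last the opening of the lactone by octadecan-1-ol, which joins the C18 chain.
- Stereochemistry: the target has no stereocentre and no double-bond geometry, so nothing has to be set.

Key step: step 4

**Route**

Step 1
Reactants: 1 dihydroferulic acid; 2 benzyl bromide
Product: 4 O-benzyldihydroferulic acid [3-(4-benzyloxy-3-methoxyphenyl)propanoic acid], via benzyl ester 3 (not isolated)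
Conditions: BnBr (2.3 equiv), K2CO3, DMF, 60 °C; then NaOH, MeOH–H2O, 60 °C; then aq. HCl to pH 2
Reagents that add atoms: benzyl bromide, BrCc1ccccc1
Why: Williamson etherification benzylates the phenoxide and the carboxylate alike, and saponification of the benzyl ester in the same pot leaves only the aryl benzyl ether, which is stable to hydroxide.

Step 2
Reactants: 4 O-benzyldihydroferulic acid; 5 N-bromosuccinimide
Product: 6 3-[4-(benzyloxy)-2-bromo-5-methoxyphenyl]propanoic acid
Conditions: NBS (1.05 equiv), MeCN, 0 °C to rt, dark
Reagents that add atoms: N-bromosuccinimide, O=C1CCC(=O)N1Br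
Why: Electrophilic aromatic bromination of a 4-alkyl-1,2-dialkoxybenzene should go to C6, which is para to the C3 methoxy group and ortho to the chain, because C2 is flanked on both sides and C5 has only one ortho oxygen, and polar conditions in the dark leave the benzylic positions alone.

Step 3
Reactants: 6 3-[4-(benzyloxy)-2-bromo-5-methoxyphenyl]propanoic acid
Product: 8 6-(benzyloxy)-4-bromo-7-methoxyindan-1-one, via acid chloride 7 (not isolated)
Conditions: (COCl)2, cat. DMF, CH2Cl2, 0 °C to rt, evaporate; then SnCl4 (1.2 equiv), CH2Cl2, −20 to 0 °C; cold 1 M HCl quench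
Reagents that add atoms: oxalyl chloride, O=C(Cl)C(=O)Cl (its chlorine is present in 7 only and leaves again on ring closure)
Why: Intramolecular Friedel–Crafts acylation can form the five-membered ring only at a carbon ortho to C1, so with C6 occupied by bromine the acylium carbon C9 should bond to C2, which the ortho methoxy group activates, while SnCl4 at low temperature is mild enough to spare the benzyl and methyl ethers.

Step 4
Reactants: 8 6-(benzyloxy)-4-bromo-7-methoxyindan-1-one; 9 3-chloroperbenzoic acid
Product: 10 7-(benzyloxy)-5-bromo-8-methoxy-3,4-dihydrocoumarin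
Conditions: mCPBA (1.5 equiv), TFA (1 equiv), CH2Cl2, 0 °C to rt, dark
Reagents that add atoms: 3-chloroperbenzoic acid, O=C(OO)c1cccc(Cl)c1
Why: Acid-catalysed addition of the peracid to the C9 carbonyl gives a tetrahedral peroxy adduct in which the aryl carbon C2 shifts from C9 to the near peroxide oxygen as 3-chlorobenzoate leaves, so that C2–C9 is replaced by C2–O–C9. The closest known reaction is the Baeyer–Villiger oxidation of 1-indanones, which gives 3,4-dihydrocoumarins by aryl migration. The six-membered lactone (O, C9, C8, C7, C1, C2) arises by ring expansion of the five-membered ketone through a 1,2-shift with insertion of one atom, not by cyclisation of an open chain. No stereocentre is formed. The step needs migration of the aryl carbon C2 in preference to the primary methylene C8, and this is secured by the methoxy group on C3, ortho to C2, whose lone pair stabilises the positive charge that builds up in the migrating ring, whereas a primary alkyl group migrates poorly. Attack of the peracid on the ring itself should be held back by the bromine at C6 and the acyl group, which both lower the electron density of the arene, and the benzyl ether is inert to the reagent.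

Step 5
Reactants: 10 7-(benzyloxy)-5-bromo-8-methoxy-3,4-dihydrocoumarin
Product: 11 7-hydroxy-8-methoxy-3,4-dihydrocoumarin
Conditions: H2 (1 atm), 10% Pd/C, NaOAc (2 equiv), AcOH–EtOAc, rt
Reagents that add atoms: none
Why: Catalytic hydrogenolysis over palladium on carbon should cleave the O-benzyl ether and the aryl C–Br bond in one operation, with acetate (which, unlike an amine, does not slow O-debenzylation) taking up the HBr and an alcohol-free medium keeping the aryl lactone closed.

Step 6
Reactants: 11 7-hydroxy-8-methoxy-3,4-dihydrocoumarin; 12 octadecan-1-ol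
Product: 13 octadecyl 3-(2,4-dihydroxy-3-methoxyphenyl)propanoate
Conditions: 12 (2.3 equiv), NaH (2.1 equiv), THF, 40 °C; then 11, 0 °C to rt, Ar; AcOH (2.2 equiv), −20 °C
Reagents that add atoms: octadecan-1-ol, CCCCCCCCCCCCCCCCCCO
Why: In this alkoxide transesterification of an aryl lactone the first equivalent of sodium octadecan-1-olate deprotonates the C4 phenol and the second adds to C9 and expels the C2 phenoxide, whose low basicity drives the opening to completion, and the cold acidic quench should give the neutral hydroxy ester before it can close again.

**Compound list**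

1 | dihydroferulic acid, 3-(4-hydroxy-3-methoxyphenyl)propanoic acid | COc1cc(CCC(=O)O)ccc1O | starting material
2 | benzyl bromide | BrCc1ccccc1 | starting material
3 | benzyl 3-[4-(benzyloxy)-3-methoxyphenyl]propanoate | COc1cc(CCC(=O)OCc2ccccc2)ccc1OCc1ccccc1 | intermediate (not isolated)
4 | O-benzyldihydroferulic acid, 3-[4-(benzyloxy)-3-methoxyphenyl]propanoic acid | COc1cc(CCC(=O)O)ccc1OCc1ccccc1 | intermediate
5 | N-bromosuccinimide | O=C1CCC(=O)N1Br | starting material
6 | 3-[4-(benzyloxy)-2-bromo-5-methoxyphenyl]propanoic acid | COc1cc(CCC(=O)O)c(Br)cc1OCc1ccccc1 | intermediate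
7 | 3-[4-(benzyloxy)-2-bromo-5-methoxyphenyl]propanoyl chloride | COc1cc(CCC(=O)Cl)c(Br)cc1OCc1ccccc1 | intermediate (not isolated)
8 | 6-(benzyloxy)-4-bromo-7-methoxyindan-1-one | O=C1CCc2c(Br)cc(OCc3ccccc3)c(OC)c21 | intermediate
9 | 3-chloroperbenzoic acid | O=C(OO)c1cccc(Cl)c1 | starting material
10 | 7-(benzyloxy)-5-bromo-8-methoxy-3,4-dihydrocoumarin (chroman-2-one) | O=C1CCc2c(Br)cc(OCc3ccccc3)c(OC)c2O1 | intermediate
11 | 7-hydroxy-8-methoxy-3,4-dihydrocoumarin | O=C1CCc2ccc(O)c(OC)c2O1 | intermediate
12 | octadecan-1-ol | CCCCCCCCCCCCCCCCCCO | starting material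
13 | octadecyl 3-(2,4-dihydroxy-3-methoxyphenyl)propanoate | CCCCCCCCCCCCCCCCCCOC(=O)CCc1ccc(O)c(OC)c1O | target

**Step count and risks**

Total step count: 6. Longest linear sequence: 6 steps (1 to 13).

Steps most likely to fail:

Step 3. The closure at the crowded C2 may be slow, and the Lewis acid may then cleave the benzyl ether, demethylate the C3 oxygen beside the new carbonyl, or allow ipso attack at the brominated C6 with loss of bromine. The fallback sets out from 1 and replaces the benzyl ether by an ester that is inert to acid, so that the ring can be closed in a strong Brønsted acid. Acetylation of 1 (Ac2O, aq. NaOH, 0 °C) should give 3-(4-acetoxy-3-methoxyphenyl)propanoic acid F1. Bromination para to the methoxy group (Br2, NaOAc, AcOH) should give 3-(4-acetoxy-2-bromo-5-methoxyphenyl)propanoic acid F2. Cyclodehydration of the free acid in Eaton's reagent (P2O5 in MeSO3H, rt to 40 °C) should give 4-bromo-7-methoxy-1-oxoindan-6-yl acetate F3. Methanolysis (K2CO3, MeOH, rt) should free 4-bromo-6-hydroxy-7-methoxyindan-1-one F4, and benzylation with 2 (K2CO3, DMF) comes back to the route at 8.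

Step 4. The peracid may add only slowly to the hindered, donor-conjugated C9 carbonyl, the C8 methylene may migrate in competition, and long exposure may oxidise the arene. The fallback keeps the shift of C2 from C9 to oxygen but runs it at the alcohol oxidation level as a Hock-type hydroperoxide rearrangement, in which no carbonyl addition is needed and aryl migration dominates. From 8, reduction (NaBH4, MeOH, 0 °C) should give racemic 6-(benzyloxy)-4-bromo-7-methoxyindan-1-ol F5. Acid-catalysed exchange with hydrogen peroxide (50% aq. H2O2, cat. H2SO4, THF, 0 °C) should give racemic 6-(benzyloxy)-4-bromo-1-hydroperoxy-7-methoxyindane F6. On treatment with BF3·OEt2 in CH2Cl2 at 0 °C this should rearrange, with re-addition of water, to racemic 7-(benzyloxy)-5-bromo-8-methoxychroman-2-ol F7. Oxidation of the lactol with Ag2CO3 on Celite in hot toluene comes back to the route at 10.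

Step 6. The hydroxy ester may close back to the lactone with loss of octadecan-1-ol during the quench or on silica, and the opening may stall if the sodium salts precipitate. The fallback forms the ester by O-alkylation of a carboxylate, which is not reversible under the conditions, instead of by acyl transfer. From 11, hydrolysis of the lactone (aq. LiOH, THF, 0 °C, Ar, then cold acidification to pH 4) should give 3-(2,4-dihydroxy-3-methoxyphenyl)propanoic acid F8. Alkylation of its carboxylate with 1-bromooctadecane (KHCO3, DMF, 45 °C), a base too weak to engage the phenols, comes back to the route at 13.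

**Further compounds**

F1 | step 3 | 3-(4-acetoxy-3-methoxyphenyl)propanoic acid | COc1cc(CCC(=O)O)ccc1OC(C)=O
F2 | step 3 | 3-(4-acetoxy-2-bromo-5-methoxyphenyl)propanoic acid | COc1cc(CCC(=O)O)c(Br)cc1OC(C)=O
F3 | step 3 | 4-bromo-7-methoxy-1-oxoindan-6-yl acetate | O=C1CCc2c(Br)cc(OC(C)=O)c(OC)c21
F4 | step 3 | 4-bromo-6-hydroxy-7-methoxyindan-1-one | O=C1CCc2c(Br)cc(O)c(OC)c21
F5 | step 4 | 6-(benzyloxy)-4-bromo-7-methoxyindan-1-ol (racemic) | OC1CCc2c(Br)cc(OCc3ccccc3)c(OC)c21
F6 | step 4 | 6-(benzyloxy)-4-bromo-1-hydroperoxy-7-methoxyindane (racemic) | OOC1CCc2c(Br)cc(OCc3ccccc3)c(OC)c21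
F7 | step 4 | 7-(benzyloxy)-5-bromo-8-methoxychroman-2-ol (racemic) | OC1CCc2c(Br)cc(OCc3ccccc3)c(OC)c2O1
F8 | step 6 | 3-(2,4-dihydroxy-3-methoxyphenyl)propanoic acid | COc1c(O)ccc(CCC(=O)O)c1O
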